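I started from a one-step world, with one share of target whatever the recipe, but the earlier runs did not fit it.

common to all: substrate 0.42 M; catalyst 10 mol%
- Wednesday's: other conformer 0.33 equiv; run made earlier
- Saturday's: other conformer 5.7 equiv; run made earlier
- north-west: other conformer 0.250 equiv; time 80 min
- west: other conformer 0.500 equiv; time 80 min
- south: other conformer 1.00 equiv; time 80 min
- east: other conformer 2.00 equiv; time 80 min
- north-east: other conformer 4.00 equiv; time 80 min

- Wednesday's (time / min: target / %, isomer of the product / %, side product / %): 3.00: 49.8, 13.6, 1.6; 8.00: 70.7, 16.9, 3.7; 15.0: 74.3, 17.2, 4.6; 40.0: 73.9, 17.0, 4.0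
- Saturday's (time / min: target / %, isomer of the product / %, side product / %): 5.00: 38.3, 37.7, 4.8; 15.0: 44.5, 38.3, 6.4; 25.0: 44.5, 38.6, 7.2; 40.0: 43.4, 37.9, 6.8

(readings scatter by 0.5 percentage points)

- a species is counted by the substrate in it: one side product counts as two
- the numbers in the tables scatter with a standard deviation of 0.5 percentage points
- "hardly changes" means that all values lie within two and a half points (for a concentration: within two and a half percent of the largest)

1. share of target in all that became target or isomer of the product or side product for north-west, west, south, east, north-east, in this order
2. how the row runs (falls, then rises / falls all the way / rises, then falls / rises all the way / hardly changes)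

Among target, isomer of the product and side product, target held 77.9 % in Wednesday's run at 40.0 min. In Saturday's run at 40.0 min, with more other conformer, it held a lower 49.3 %, so I treated the charge as two pools. Both runs began at [substrate] = 0.42 M.

Wednesday's target read 74.3 % at 15.0 min and 73.9 % at 40.0 min. I read that level stretch as a finished run, and the asked 80 min lay beyond it, so I reckoned with final amounts.

The percentages count both charges, so per substrate charged the products came to 1.26 on Wednesday and 5.90 on Saturday. A straight line through these gave 0.864 per equiv of other conformer and 0.977 from the substrate pool. By that line, target made up 41.5 % of the conformer pool's products and 88.5 % of the substrate pool's.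

I carried one quantity, the balance point, the equivalents of other conformer at which the two pools give equal product: 1.13 equiv. In my reckoning the share of target, a selectivity, was the mean of the two pool shares, weighted by the balance point and the equivalents charged. Since the conformer pool's share was the lower, my row fell, from 80.0 % in north-west to 51.8 % in north-east.

The forecast, “Assuming the yields add linearly”, gave 79.4 %, 73.7 %, 66.3 %, 58.6 % and 52.3 %, which falls all the way, close to my figures but not identical.

The flasks gave 80.0 %, 74.7 %, 67.8 %, 60.3 % and 53.0 %: the row falls all the way.

    substrate ⇌ other conformer (K = 0.100, k = 0.0830 min⁻¹)
    substrate + catalyst → catalyst + target (k = 8.20 L mol⁻¹ min⁻¹)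
    catalyst + other conformer → catalyst + isomer of the product (k = 13.0 L mol⁻¹ min⁻¹)
    substrate + target → side product (k = 0.0400 L mol⁻¹ min⁻¹)
    2 substrate → homo dimer (k = 0.0550 L mol⁻¹ min⁻¹)

A run ten times as long left the north-east share unchanged, with 0 % substrate there at 80.0 min. South stood at 0.885 of the balance point, where my weighting gave 66.4 % and the flask 67.8 %. North-east stood at 3.54 of it, where the weighting gave 51.8 % and the flask 53.0 %.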